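The 26-membered diolide is cut at C6b–C1'b. Locants: each heterocycle is N1, C2 (methyl), C3 (ester oxygen), C6 (chain); a = imine ring A, b = amine ring B; C1'–C8' run from C6 to the chain carbonyl. Because C6b bears, besides N1b, only an unfunctionalised methylene chain, ring B can be carried as an alanine-derived lactam enol phosphate. One operation, hydroboration of a terminal alkene followed by intramolecular B-alkyl Suzuki coupling, forms C6b–C1'b and closes the macrocycle. Its precursor is an open diester: the ring B enol phosphate acylated at O3b by the C8'a acid, whose O3a carries oct-7-enoate, C2a a benzyl ether and C6a NHBoc.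

Key step: step 19

Remark on the chemistry: C2a ends as an sp2 carbon, so its configuration in the intermediates is free; (S) is chosen because ethyl (S)-lactate then gives C3a (S) by chelate control. The C2a oxygen is carried as a benzyl ether, which survives the borane and is removed in the same hydrogenation that sets C6b, so no fluoride or base meets the O3a ester while C2a is a free hydroxyl.

Remark on the chemistry: the sense of addition in step 6 is assigned from the chelated chair transition state usual for Grignard reagents in CH2Cl2; should the open transition state prevail, (S)-2-methylpropane-2-sulfinamide would be used in step 5.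

**Ring A half (steps 1–10)**

Step 1
Reactants: 1 ethyl (S)-lactate
Product: 2 ethyl (2S)-2-(benzyloxy)propanoate
Conditions: BnOC(=NH)CCl3, TfOH (cat.), cyclohexane/CH2Cl2, rt
Reagents that add atoms: benzyl 2,2,2-trichloroacetimidate, N=C(OCc1ccccc1)C(Cl)(Cl)Cl
Why: Acid-catalysed trichloroacetimidate benzylation alkylates the hydroxyl without base, so the lactate centre should not racemise.

Step 2
Reactants: 2 ethyl (2S)-2-(benzyloxy)propanoate
Product: 3 (2S)-2-(benzyloxy)propanal
Conditions: i-Bu2AlH, CH2Cl2, −78 °C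
Reagents that add atoms: none
Why: Partial ester reduction stops at the tetrahedral aluminium hemiacetal at low temperature and releases the aldehyde on work-up; the aldehyde is used at once to avoid epimerisation.

Step 3
Reactants: 3 (2S)-2-(benzyloxy)propanal
Product: 4 (3S,4S)-4-(benzyloxy)pent-1-yn-3-ol
Conditions: MgBr2·OEt2, CH2Cl2, −78 °C; HC≡CMgBr (THF), −78 → −20 °C
Reagents that add atoms: ethynylmagnesium bromide, C#C[Mg]Br
Why: Cram chelate-controlled Grignard addition: magnesium bridges the aldehyde and benzyloxy oxygens, the acetylide attacks anti to the methyl group and sets C3 (future C3a) as S (syn); the minor epimer should be removable by chromatography.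

Step 4
Reactants: 4 (3S,4S)-4-(benzyloxy)pent-1-yn-3-ol
Product: 5 {[(3S,4S)-4-(benzyloxy)pent-1-yn-3-yl]oxy}triethylsilane
Conditions: Et3SiCl, imidazole, CH2Cl2, 0 °C → rt
Reagents that add atoms: chlorotriethylsilane, CC[Si](Cl)(CC)CC
Why: Routine silyl ether formation masks the alcohol so that the alkyne can be metalated cleanly.

Step 5
Reactants: 6 methyl 9-oxononanoate; 7 (R)-2-methylpropane-2-sulfinamide
Product: 8 methyl (9E)-9-{[(R)-tert-butylsulfinyl]imino}nonanoate
Conditions: CuSO4, CH2Cl2, rt
Reagents that add atoms: none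
Why: Ellman condensation of an aldehyde with the sulfinamide over a dehydrating Lewis acid gives the E N-sulfinyl aldimine; the methyl ester is inert.

Step 6
Reactants: 5 {[(3S,4S)-4-(benzyloxy)pent-1-yn-3-yl]oxy}triethylsilane; 8 methyl (9E)-9-{[(R)-tert-butylsulfinyl]imino}nonanoate
Product: 10 methyl (9R,12S,13S)-13-(benzyloxy)-9-{[(R)-tert-butylsulfinyl]amino}-12-[(triethylsilyl)oxy]tetradec-10-ynoate, via alkynylmagnesium bromide 9 (not isolated)
Conditions: EtMgBr, THF, 0 → 40 °C; then 8, CH2Cl2, −78 °C → rt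
Reagents that add atoms: none
Why: Ellman addition of an alkynyl Grignard reagent in a non-coordinating solvent: a six-membered chair transition state with magnesium on the sulfinyl oxygen and tert-butyl equatorial delivers the alkynyl group to the Si face of the aldimine and sets C9 (future C6a) as R; alkynylmagnesium halides should not attack the methyl ester at this temperature.

Step 7
Reactants: 10 methyl (9R,12S,13S)-13-(benzyloxy)-9-{[(R)-tert-butylsulfinyl]amino}-12-[(triethylsilyl)oxy]tetradec-10-ynoate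
Product: 12 methyl (9R,12S,13S)-13-(benzyloxy)-9-[(tert-butoxycarbonyl)amino]-12-hydroxytetradec-10-ynoate, via amino alcohol hydrochloride 11 (not isolated)
Conditions: HCl (4 M in dioxane), MeOH, 0 °C → rt; then Boc2O, Et3N, CH2Cl2, rt
Reagents that add atoms: di-tert-butyl dicarbonate, CC(C)(C)OC(=O)OC(=O)OC(C)(C)C
Why: Acidic methanolysis cleaves the N–S bond and the triethylsilyl ether together, and carbamate formation then takes place only at the amine, the hindered alcohol staying free.

Step 8
Reactants: 12 methyl (9R,12S,13S)-13-(benzyloxy)-9-[(tert-butoxycarbonyl)amino]-12-hydroxytetradec-10-ynoate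
Product: 13 methyl (9R,12S,13S)-13-(benzyloxy)-9-[(tert-butoxycarbonyl)amino]-12-hydroxytetradecanoate
Conditions: H2 (1 atm), PtO2, EtOAc, rt
Reagents that add atoms: none
Why: Heterogeneous hydrogenation over platinum saturates the alkyne and should leave the alkyl benzyl ether intact; no stereocentre is touched.

Step 9
Reactants: 13 methyl (9R,12S,13S)-13-(benzyloxy)-9-[(tert-butoxycarbonyl)amino]-12-hydroxytetradecanoate; 14 oct-7-enoic acid
Product: 15 methyl (9R,12S,13S)-13-(benzyloxy)-9-[(tert-butoxycarbonyl)amino]-12-(oct-7-enoyloxy)tetradecanoate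
Conditions: EDC·HCl, DMAP, CH2Cl2, 0 °C → rt
Reagents that add atoms: none
Why: Steglich esterification of the only free hydroxyl (O3a).

Step 10
Reactants: 15 methyl (9R,12S,13S)-13-(benzyloxy)-9-[(tert-butoxycarbonyl)amino]-12-(oct-7-enoyloxy)tetradecanoate
Product: 16 (9R,12S,13S)-13-(benzyloxy)-9-[(tert-butoxycarbonyl)amino]-12-(oct-7-enoyloxy)tetradecanoic acid
Conditions: Me3SnOH, ClCH2CH2Cl, 70 °C; dilute HCl work-up
Reagents that add atoms: trimethyltin hydroxide, C[Sn](C)(C)O
Why: Trimethyltin hydroxide ester cleavage hydrolyses unhindered methyl esters and should spare the hindered secondary octenoate and the carbamate.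

**Ring B fragment (steps 11–17)**

Step 11
Reactants: 17 N-Boc-L-alanine N-methoxy-N-methylamide
Product: 18 N-Boc-L-alaninal, tert-butyl N-[(2S)-1-oxopropan-2-yl]carbamate
Conditions: LiAlH4, THF, 0 °C; aq. KHSO4
Reagents that add atoms: none
Why: Fehrentz–Castro reduction: the N-methoxy-N-methylamide forms a stable chelated tetrahedral intermediate, so reduction stops at the aldehyde without racemisation; the aldehyde is used at once.

Step 12
Reactants: 18 N-Boc-L-alaninal
Product: 20 tert-butyl N-[(1S)-1-[(2S)-5-oxooxolan-2-yl]ethyl]carbamate, via hydroxy ester 19 (not isolated)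
Conditions: BrZnCH2CH2CO2Et, TiCl(OiPr)3, THF/CH2Cl2, −20 → 0 °C; then PPTS, toluene, 60 °C
Reagents that add atoms: (3-ethoxy-3-oxopropyl)zinc bromide, CCOC(=O)CC[Zn]Br
Why: Homoaldol addition of a titanium ester homoenolate to an N-Boc α-amino aldehyde under Cram cyclic (chelate) control: titanium binds the carbamate and the aldehyde oxygen, the nucleophile enters anti to the methyl group and sets C4 (future C3b) as S, syn to nitrogen; mild acid then lactonises the γ-hydroxy ester, and any anti isomer should be separable at the lactone.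

Step 13
Reactants: 20 tert-butyl N-[(1S)-1-[(2S)-5-oxooxolan-2-yl]ethyl]carbamate
Product: 22 (5S,6S)-5-hydroxy-6-methylpiperidin-2-one, via aminolactone trifluoroacetate 21 (not isolated)
Conditions: CF3CO2H, CH2Cl2, 0 °C → rt; then Et3N, MeOH, rt
Reagents that add atoms: none
Why: Boc acidolysis, then lactone-to-lactam ring expansion (O-to-N acyl transfer through a six-membered transition state) gives the more stable δ-lactam with both centres untouched.

Step 14
Reactants: 22 (5S,6S)-5-hydroxy-6-methylpiperidin-2-one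
Product: 23 (5S,6S)-6-methyl-5-[(triethylsilyl)oxy]piperidin-2-one
Conditions: Et3SiCl, imidazole, DMF, rt
Reagents that add atoms: chlorotriethylsilane, CC[Si](Cl)(CC)CC
Why: Silyl ether formation at the alcohol; the lactam N–H is not silylated under these conditions.

Step 15
Reactants: 23 (5S,6S)-6-methyl-5-[(triethylsilyl)oxy]piperidin-2-one
Product: 24 tert-butyl (2S,3S)-2-methyl-6-oxo-3-[(triethylsilyl)oxy]piperidine-1-carboxylate
Conditions: Boc2O, DMAP, Et3N, CH2Cl2, rt
Reagents that add atoms: di-tert-butyl dicarbonate, CC(C)(C)OC(=O)OC(=O)OC(C)(C)C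
Why: DMAP-catalysed N-acylation of the lactam gives the imide-type N-Boc lactam needed for clean enolisation.

Step 16
Reactants: 24 tert-butyl (2S,3S)-2-methyl-6-oxo-3-[(triethylsilyl)oxy]piperidine-1-carboxylate
Product: 26 tert-butyl (2S,3S)-6-[(diphenoxyphosphoryl)oxy]-2-methyl-3-[(triethylsilyl)oxy]-3,4-dihydro-2H-pyridine-1-carboxylate, via potassium enolate 25 (not isolated)
Conditions: KN(SiMe3)2, THF, −78 °C; then (PhO)2P(O)Cl, −78 °C
Reagents that add atoms: diphenyl chlorophosphate, O=P(Cl)(Oc1ccccc1)Oc1ccccc1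
Why: Kinetic enolisation of the N-Boc lactam and O-phosphorylation of the enolate (ketene aminal phosphate formation); no other acidic C–H or N–H is present.

Step 17
Reactants: 26 tert-butyl (2S,3S)-6-[(diphenoxyphosphoryl)oxy]-2-methyl-3-[(triethylsilyl)oxy]-3,4-dihydro-2H-pyridine-1-carboxylate
Product: 27 tert-butyl (2S,3S)-6-[(diphenoxyphosphoryl)oxy]-3-hydroxy-2-methyl-3,4-dihydro-2H-pyridine-1-carboxylate
Conditions: HF·pyridine, pyridine, THF, 0 °C
Reagents that add atoms: none
Why: Buffered fluoride desilylation removes the triethylsilyl ether under conditions that should be too mild to protonate the enecarbamate or attack the phosphate triester.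

**Union, macrocyclisation and endgame (steps 18–22)**

Step 18
Reactants: 16 (9R,12S,13S)-13-(benzyloxy)-9-[(tert-butoxycarbonyl)amino]-12-(oct-7-enoyloxy)tetradecanoic acid; 27 tert-butyl (2S,3S)-6-[(diphenoxyphosphoryl)oxy]-3-hydroxy-2-methyl-3,4-dihydro-2H-pyridine-1-carboxylate
Product: 28 tert-butyl (2S,3S)-3-{[(9R,12S,13S)-13-(benzyloxy)-9-[(tert-butoxycarbonyl)amino]-12-(oct-7-enoyloxy)tetradecanoyl]oxy}-6-[(diphenoxyphosphoryl)oxy]-2-methyl-3,4-dihydro-2H-pyridine-1-carboxylate (open-chain alkene enol phosphate)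
Conditions: EDC·HCl, DMAP, CH2Cl2, 0 °C → rt
Reagents that add atoms: none
Why: Steglich esterification of the secondary alcohol O3b; the enol phosphate and both carbamates are inert to carbodiimide and DMAP.

Step 19
Reactants: 28 open-chain alkene enol phosphate
Product: 30 macrocyclic enecarbamate (26-membered diolide; C5b=C6b; N1b-Boc; C6a NHBoc; O2a benzyl), via B-alkyl-9-BBN 29 (not isolated)
Conditions: 9-BBN, THF, 0 °C → rt; then syringe-pump addition to PdCl2(dppf), AsPh3, Cs2CO3, DMF/THF/H2O, 50 °C (about 1 mM)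
Reagents that add atoms: none
Why: 9-BBN adds anti-Markovnikov to the monosubstituted alkene and places boron on C1'b; zerovalent palladium then inserts into the C6b–O bond of the enol phosphate, the base-activated borate transfers its primary alkyl group to palladium, and reductive elimination forms C6b–C1'b. The closest known reaction types are the B-alkyl Suzuki–Miyaura coupling of lactam-derived enol phosphates and B-alkyl Suzuki macrocyclisation. The 26-membered ring closes end to end by intramolecular transmetalation, through a palladacycle that contracts on reductive elimination, and slow addition at high dilution should favour this over oligomerisation. No stereocentre is formed, since C6b stays sp2. The step needs chemoselective hydroboration, which is secured because the only other alkene is the trisubstituted, phosphate- and carbamate-bearing enecarbamate alkene, and because esters, carbamates and the benzyl ether are inert to 9-BBN, whereas a C2a ketone would not be. The bidentate dppf ligand should favour reductive elimination over β-hydride elimination of the alkylpalladium intermediate.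

Step 20
Reactants: 30 macrocyclic enecarbamate
Product: 31 saturated diolide alcohol (ring B all-cis N-Boc piperidine, 2S,3S,6R; C3a bears (1S)-1-hydroxyethyl)
Conditions: H2 (3 atm), Pd(OH)2/C, EtOAc/EtOH, rt
Reagents that add atoms: none
Why: Heterogeneous hydrogenation: allylic 1,3-strain with the N-Boc group makes the C2b methyl axial, hydrogen adds to C5b=C6b from the opposite face and sets C6b as R (chain cis to methyl and to O3b), and the same catalyst hydrogenolyses the benzyl ether.

Step 21
Reactants: 31 saturated diolide alcohol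
Product: 32 diolide methyl ketone (C2a=O)
Conditions: Dess–Martin periodinane, NaHCO3, CH2Cl2, 0 °C → rt
Reagents that add atoms: none
Why: Dess–Martin oxidation of the secondary alcohol under buffered, non-basic conditions that should neither enolise C3a nor move the O3a acyl group; the crude alcohol is oxidised without delay.

Step 22
Reactants: 32 diolide methyl ketone
Product: 34 CNP0304114.1 (target), via diamino ketone bis(trifluoroacetate) 33 (not isolated)
Conditions: CF3CO2H, CH2Cl2, 0 °C; then aq. NaHCO3, CH2Cl2, rt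
Reagents that add atoms: none
Why: Acidolysis of both Boc groups, then spontaneous condensation of the C6a primary amine with the C2a ketone on neutralisation (six-membered cyclic imine formation) closes ring A; the secondary amine of ring B cannot form an imine.

**Compound list**

1 | ethyl (S)-lactate | C[C@H](O)C(=O)OCC | starting material
2 | ethyl (2S)-2-(benzyloxy)propanoate | C[C@H](OCc1ccccc1)C(=O)OCC | intermediate
3 | (2S)-2-(benzyloxy)propanal | C[C@H](OCc1ccccc1)C=O | intermediate
4 | (3S,4S)-4-(benzyloxy)pent-1-yn-3-ol | C#C[C@H](O)[C@H](C)OCc1ccccc1 | intermediate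
5 | {[(3S,4S)-4-(benzyloxy)pent-1-yn-3-yl]oxy}triethylsilane | C#C[C@H](O[Si](CC)(CC)CC)[C@H](C)OCc1ccccc1 | intermediate
6 | methyl 9-oxononanoate | COC(=O)CCCCCCCC=O | starting material
7 | (R)-2-methylpropane-2-sulfinamide | CC(C)(C)[S@@](=O)N | starting material
8 | methyl (9E)-9-{[(R)-tert-butylsulfinyl]imino}nonanoate | COC(=O)CCCCCCC/C=N/[S@](=O)C(C)(C)C | intermediate
9 | alkynylmagnesium bromide of 5, formed in situ | Br[Mg]C#C[C@H](O[Si](CC)(CC)CC)[C@H](C)OCc1ccccc1 | intermediate
10 | methyl (9R,12S,13S)-13-(benzyloxy)-9-{[(R)-tert-butylsulfinyl]amino}-12-[(triethylsilyl)oxy]tetradec-10-ynoate | COC(=O)CCCCCCC[C@@H](N[S@](=O)C(C)(C)C)C#C[C@H](O[Si](CC)(CC)CC)[C@H](C)OCc1ccccc1 | intermediate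
11 | methyl (9R,12S,13S)-9-amino-13-(benzyloxy)-12-hydroxytetradec-10-ynoate hydrochloride, formed in situ | COC(=O)CCCCCCC[C@@H](N)C#C[C@H](O)[C@H](C)OCc1ccccc1.Cl | intermediate
12 | methyl (9R,12S,13S)-13-(benzyloxy)-9-[(tert-butoxycarbonyl)amino]-12-hydroxytetradec-10-ynoate | COC(=O)CCCCCCC[C@@H](NC(=O)OC(C)(C)C)C#C[C@H](O)[C@H](C)OCc1ccccc1 | intermediate
13 | methyl (9R,12S,13S)-13-(benzyloxy)-9-[(tert-butoxycarbonyl)amino]-12-hydroxytetradecanoate | COC(=O)CCCCCCC[C@@H](NC(=O)OC(C)(C)C)CC[C@H](O)[C@H](C)OCc1ccccc1 | intermediate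
14 | oct-7-enoic acid | C=CCCCCCC(=O)O | starting material
15 | methyl (9R,12S,13S)-13-(benzyloxy)-9-[(tert-butoxycarbonyl)amino]-12-(oct-7-enoyloxy)tetradecanoate | COC(=O)CCCCCCC[C@@H](NC(=O)OC(C)(C)C)CC[C@H](OC(=O)CCCCCC=C)[C@H](C)OCc1ccccc1 | intermediate
16 | (9R,12S,13S)-13-(benzyloxy)-9-[(tert-butoxycarbonyl)amino]-12-(oct-7-enoyloxy)tetradecanoic acid | OC(=O)CCCCCCC[C@@H](NC(=O)OC(C)(C)C)CC[C@H](OC(=O)CCCCCC=C)[C@H](C)OCc1ccccc1 | intermediate
17 | N-Boc-L-alanine N-methoxy-N-methylamide | C[C@H](NC(=O)OC(C)(C)C)C(=O)N(C)OC | starting material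
18 | N-Boc-L-alaninal, tert-butyl N-[(2S)-1-oxopropan-2-yl]carbamate | C[C@H](NC(=O)OC(C)(C)C)C=O | intermediate
19 | ethyl (4S,5S)-5-[(tert-butoxycarbonyl)amino]-4-hydroxyhexanoate, formed in situ | CCOC(=O)CC[C@H](O)[C@H](C)NC(=O)OC(C)(C)C | intermediate
20 | tert-butyl N-[(1S)-1-[(2S)-5-oxooxolan-2-yl]ethyl]carbamate | C[C@H](NC(=O)OC(C)(C)C)[C@@H]1CCC(=O)O1 | intermediate
21 | (5S)-5-[(1S)-1-aminoethyl]oxolan-2-one trifluoroacetate, formed in situ | C[C@H](N)[C@@H]1CCC(=O)O1.OC(=O)C(F)(F)F | intermediate
22 | (5S,6S)-5-hydroxy-6-methylpiperidin-2-one | C[C@@H]1NC(=O)CC[C@@H]1O | intermediate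
23 | (5S,6S)-6-methyl-5-[(triethylsilyl)oxy]piperidin-2-one | C[C@@H]1NC(=O)CC[C@@H]1O[Si](CC)(CC)CC | intermediate
24 | tert-butyl (2S,3S)-2-methyl-6-oxo-3-[(triethylsilyl)oxy]piperidine-1-carboxylate | C[C@@H]1N(C(=O)OC(C)(C)C)C(=O)CC[C@@H]1O[Si](CC)(CC)CC | intermediate
25 | potassium enolate of 24, formed in situ | C[C@@H]1N(C(=O)OC(C)(C)C)C([O-])=CC[C@@H]1O[Si](CC)(CC)CC.[K+] | intermediate
26 | tert-butyl (2S,3S)-6-[(diphenoxyphosphoryl)oxy]-2-methyl-3-[(triethylsilyl)oxy]-3,4-dihydro-2H-pyridine-1-carboxylate | C[C@@H]1N(C(=O)OC(C)(C)C)C(OP(=O)(Oc2ccccc2)Oc2ccccc2)=CC[C@@H]1O[Si](CC)(CC)CC | intermediate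
27 | tert-butyl (2S,3S)-6-[(diphenoxyphosphoryl)oxy]-3-hydroxy-2-methyl-3,4-dihydro-2H-pyridine-1-carboxylate | C[C@@H]1N(C(=O)OC(C)(C)C)C(OP(=O)(Oc2ccccc2)Oc2ccccc2)=CC[C@@H]1O | intermediate
28 | open-chain alkene enol phosphate: tert-butyl (2S,3S)-3-{[(9R,12S,13S)-13-(benzyloxy)-9-[(tert-butoxycarbonyl)amino]-12-(oct-7-enoyloxy)tetradecanoyl]oxy}-6-[(diphenoxyphosphoryl)oxy]-2-methyl-3,4-dihydro-2H-pyridine-1-carboxylate | C=CCCCCCC(=O)O[C@H]([C@H](C)OCc1ccccc1)CC[C@H](NC(=O)OC(C)(C)C)CCCCCCCC(=O)O[C@H]2CC=C(OP(=O)(Oc3ccccc3)Oc3ccccc3)N(C(=O)OC(C)(C)C)[C@H]2C | intermediate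
29 | B-alkyl-9-BBN of 28 (boron on C1'b), formed in situ | O=C(CCCCCCCB1C2CCCC1CCC2)O[C@H]([C@H](C)OCc1ccccc1)CC[C@H](NC(=O)OC(C)(C)C)CCCCCCCC(=O)O[C@H]2CC=C(OP(=O)(Oc3ccccc3)Oc3ccccc3)N(C(=O)OC(C)(C)C)[C@H]2C | intermediate
30 | 26-membered diolide with C5b=C6b enecarbamate: ring B N-Boc tetrahydropyridine (2S,3S), C6a (R) NHBoc, C3a (S) bearing (1S)-1-(benzyloxy)ethyl | O1[C@H]([C@H](C)OCc3ccccc3)CC[C@H](NC(=O)OC(C)(C)C)CCCCCCCC(=O)O[C@H]2CC=C(CCCCCCCC1=O)N(C(=O)OC(C)(C)C)[C@H]2C | intermediate
31 | 26-membered diolide with all-cis N-Boc piperidine ring B (2S,3S,6R), C6a (R) NHBoc, C3a (S) bearing (1S)-1-hydroxyethyl | O1[C@H]([C@H](C)O)CC[C@H](NC(=O)OC(C)(C)C)CCCCCCCC(=O)O[C@H]2CC[C@@H](CCCCCCCC1=O)N(C(=O)OC(C)(C)C)[C@H]2C | intermediate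
32 | the same diolide with acetyl at C3a (C2a ketone) | O1[C@H](C(C)=O)CC[C@H](NC(=O)OC(C)(C)C)CCCCCCCC(=O)O[C@H]2CC[C@@H](CCCCCCCC1=O)N(C(=O)OC(C)(C)C)[C@H]2C | intermediate
33 | diamino ketone (both Boc groups removed) as bis(trifluoroacetate), formed in situ | O1[C@H](C(C)=O)CC[C@H](N)CCCCCCCC(=O)O[C@H]2CC[C@@H](CCCCCCCC1=O)N[C@H]2C.OC(=O)C(F)(F)F.OC(=O)C(F)(F)F | intermediate
34 | CNP0304114.1: ring A cyclic imine (3S,6R), ring B all-cis piperidine (2S,3S,6R) | CC1=N[C@@H]2CCCCCCCC(=O)O[C@H]3CC[C@@H](CCCCCCCC(=O)O[C@H]1CC2)N[C@H]3C | target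

**Count and risks**

Total step count: 22. Longest linear sequence: 14 steps (steps 1–4, 6–10, 18–22, from ethyl (S)-lactate).

Steps most likely to fail:

1. Step 19. Intermolecular coupling may outrun ring closure and give oligomers, the alkylborane may be lost by protodeboronation or β-hydride elimination, and the enol phosphate may be hydrolysed back to the lactam by the aqueous base. Fallback: the same C6b–C1'b bond is made intermolecularly and the ring is closed by lactonisation. The fallback sets out from 15 and 26. Hydroboration of 15 with 9-BBN in THF should give the B-alkyl-9-BBN of 15 F1, which is coupled with 26 (PdCl2(dppf), Cs2CO3, DMF/THF/H2O, 50 °C) to the open coupled methyl ester F2. Me3SnOH in ClCH2CH2Cl frees the seco acid silyl ether F3, and HF·pyridine in THF/pyridine gives the seco hydroxy acid F4. Yamaguchi macrolactonisation (2,4,6-trichlorobenzoyl chloride, Et3N, then DMAP, toluene, high dilution) forms the O3b–C8'a ester and comes back to the route at 30.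

2. Step 12. Chelate and open transition states may compete, giving poor facial selectivity at the new carbinol centre, and aldehyde 18 may epimerise before it reacts. Fallback: substrate control is replaced by catalyst control. The fallback sets out from 18. Lithium ethyl propiolate (ethyl propiolate, LiN(SiMe3)2, THF, −78 °C) should give ethyl (4S,5S)-5-[(tert-butoxycarbonyl)amino]-4-hydroxyhex-2-ynoate F5 together with its (4R,5S) epimer F6. The unseparated mixture is oxidised with Dess–Martin periodinane to ethyl (5S)-5-[(tert-butoxycarbonyl)amino]-4-oxohex-2-ynoate F7. Noyori transfer hydrogenation with RuCl[(R,R)-TsDPEN](p-cymene) in i-PrOH, in which the alkynyl group takes the place of the aryl group of the usual model, should return F5 alone. Hydrogenation (H2, Pd/C, EtOAc) saturates the alkyne and comes back to the route at 19, which is lactonised to 20 as in step 12.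

3. Step 10. The reagent may fail to distinguish the two esters, so that the secondary octenoate is cleaved along with the methyl ester, or the hindered substrate may react too slowly. Fallback: the chain acid is carried as an orthogonal allyl ester. The fallback sets out from 13. LiOH in THF/H2O gives the hydroxy acid F8, and allyl bromide with KHCO3 in DMF alkylates the carboxylate only, giving the allyl ester F9. Steglich esterification with 14 (EDC·HCl, DMAP, CH2Cl2) gives the allyl ester octenoate F10. Pd(PPh3)4 and morpholine in THF remove the allyl group by π-allyl transfer without touching the octenoate or the terminal alkene, and the fallback comes back to the route at 16.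

Further compounds

F1 | step 19 | B-alkyl-9-BBN of 15 | COC(=O)CCCCCCC[C@@H](NC(=O)OC(C)(C)C)CC[C@H](OC(=O)CCCCCCCB1C2CCCC1CCC2)[C@H](C)OCc1ccccc1
F2 | step 19 | open coupled methyl ester (C6b–C1'b formed, O3b triethylsilyl ether) | COC(=O)CCCCCCC[C@@H](NC(=O)OC(C)(C)C)CC[C@H](OC(=O)CCCCCCCC1=CC[C@H](O[Si](CC)(CC)CC)[C@H](C)N1C(=O)OC(C)(C)C)[C@H](C)OCc1ccccc1
F3 | step 19 | seco acid silyl ether | OC(=O)CCCCCCC[C@@H](NC(=O)OC(C)(C)C)CC[C@H](OC(=O)CCCCCCCC1=CC[C@H](O[Si](CC)(CC)CC)[C@H](C)N1C(=O)OC(C)(C)C)[C@H](C)OCc1ccccc1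
F4 | step 19 | seco hydroxy acid | OC(=O)CCCCCCC[C@@H](NC(=O)OC(C)(C)C)CC[C@H](OC(=O)CCCCCCCC1=CC[C@H](O)[C@H](C)N1C(=O)OC(C)(C)C)[C@H](C)OCc1ccccc1
F5 | step 12 | ethyl (4S,5S)-5-[(tert-butoxycarbonyl)amino]-4-hydroxyhex-2-ynoate | CCOC(=O)C#C[C@H](O)[C@H](C)NC(=O)OC(C)(C)C
F6 | step 12 | ethyl (4R,5S)-5-[(tert-butoxycarbonyl)amino]-4-hydroxyhex-2-ynoate | CCOC(=O)C#C[C@@H](O)[C@H](C)NC(=O)OC(C)(C)C
F7 | step 12 | ethyl (5S)-5-[(tert-butoxycarbonyl)amino]-4-oxohex-2-ynoate | CCOC(=O)C#CC(=O)[C@H](C)NC(=O)OC(C)(C)C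
F8 | step 10 | (9R,12S,13S)-13-(benzyloxy)-9-[(tert-butoxycarbonyl)amino]-12-hydroxytetradecanoic acid | OC(=O)CCCCCCC[C@@H](NC(=O)OC(C)(C)C)CC[C@H](O)[C@H](C)OCc1ccccc1
F9 | step 10 | prop-2-en-1-yl (9R,12S,13S)-13-(benzyloxy)-9-[(tert-butoxycarbonyl)amino]-12-hydroxytetradecanoate | C=CCOC(=O)CCCCCCC[C@@H](NC(=O)OC(C)(C)C)CC[C@H](O)[C@H](C)OCc1ccccc1
F10 | step 10 | prop-2-en-1-yl (9R,12S,13S)-13-(benzyloxy)-9-[(tert-butoxycarbonyl)amino]-12-(oct-7-enoyloxy)tetradecanoate | C=CCOC(=O)CCCCCCC[C@@H](NC(=O)OC(C)(C)C)CC[C@H](OC(=O)CCCCCC=C)[C@H](C)OCc1ccccc1
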